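**Plan**
- Retrosynthetic cuts, in order: the enone Cα=Cβ bond (Claisen–Schmidt); the ring-A aryl–C(=O) bond (directed lithiation/acetylation); C1''–C2'' together with C3''–CH3 (key step); C6''–C7'' (isopropenyl Grignard on a Weinreb amide) and aryl–C1'' (lithiation/formylation of resorcinol bis-MOM ether).
- Enabling feature: with the side chain numbered C1'' (benzylic) to C8'', the C2''=C3'' alkene carries its C3'' methyl cis to C1''. That is the outcome of syn Me–Al addition across a terminal alkyne followed by exchange of aluminium for a benzylic carbon. Both benzene rings are bought and no ring is formed.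
- Forward: the chiral enyne (steps 1–4) and the benzylic chloride (steps 5–8) are made separately and joined with AlMe3 in step 9. Ring A is then acetylated (step 10), the enone is built by aldol condensation (step 11) and all protecting groups are removed (step 12).
- Stereochemistry: C6'' (R) comes from CBS reduction of the isopropenyl ketone (step 3) and is carried as a TBS ether. C2''=C3'' (E) comes from syn carbometalation and stereoretentive coupling. The enone (E) comes from thermodynamic dehydration.

Key step: step 9

Remark: isopropenylmagnesium bromide (THF solution; otherwise from 2-bromopropene and Mg), N-methoxy-N-methylacetamide and 4-(methoxymethoxy)benzaldehyde (otherwise one step from 4-hydroxybenzaldehyde and MOMCl) are taken as purchased.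

**Route**

Step 1
Reactants: 1 pent-4-ynoic acid
Product: 2 N-methoxy-N-methylpent-4-ynamide
Conditions: MeNH(OMe)·HCl, EDC·HCl, Et3N, DMAP (cat.), CH2Cl2, 0 °C → rt
Reagents that add atoms: N,O-dimethylhydroxylamine hydrochloride, CNOC.Cl
Why: Carbodiimide-mediated amide coupling (Weinreb amide formation) is routine for a simple carboxylic acid and leaves the terminal alkyne untouched.

Step 2
Reactants: 2 N-methoxy-N-methylpent-4-ynamide; 3 isopropenylmagnesium bromide
Product: 4 2-methylhept-1-en-6-yn-3-one
Conditions: 3 (2.5 equiv), THF, −20 → 0 °C; inverse quench into cold 1 M HCl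
Reagents that add atoms: isopropenylmagnesium bromide (3), C=C(C)[Mg]Br
Why: Weinreb ketone synthesis stops at the ketone, the surplus Grignard reagent covers any deprotonation of the alkyne C–H (restored at the quench), and the cold acidic quench keeps the released N,O-dimethylhydroxylamine protonated so that it cannot add to the new enone.

Step 3
Reactants: 4 2-methylhept-1-en-6-yn-3-one
Product: 5 (3R)-2-methylhept-1-en-6-yn-3-ol
Conditions: (S)-Me-CBS oxazaborolidine (0.2 equiv), catecholborane, toluene, −78 °C; MeOH
Reagents that add atoms: none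
Why: Corey–Bakshi–Shibata reduction, in which the carbonyl oxygen binds the ring boron on the side of the smaller CH2CH2C≡CH group, the α-branched isopropenyl group plays the role of the large substituent (as phenyl does in acetophenone), and hydride delivery from the N-bound borane should set C3 as (R) with the (S)-catalyst, while catecholborane at −78 °C does not hydroborate the alkyne or the alkene.

Step 4
Reactants: 5 (3R)-2-methylhept-1-en-6-yn-3-ol
Product: 6 tert-butyldimethyl{[(3R)-2-methylhept-1-en-6-yn-3-yl]oxy}silane
Conditions: TBSCl, imidazole, DMF, rt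
Reagents that add atoms: tert-butyldimethylsilyl chloride, CC(C)(C)[Si](C)(C)Cl
Why: Standard silylation of a secondary alcohol, giving an ether that tolerates AlMe3, organolithiums and ethanolic KOH and is cleaved together with the MOM groups at the end.

Step 5
Reactants: 7 resorcinol
Product: 8 1,3-bis(methoxymethoxy)benzene
Conditions: MOMCl, i-Pr2NEt, CH2Cl2, 0 °C → rt
Reagents that add atoms: chloromethyl methyl ether, COCCl
Why: Williamson-type O-alkylation of both phenols installs the acetals that later direct both lithiations.

Step 6
Reactants: 8 1,3-bis(methoxymethoxy)benzene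
Product: 10 2,6-bis(methoxymethoxy)benzaldehyde, via 2-lithio-1,3-bis(methoxymethoxy)benzene 9 (not isolated)
Conditions: n-BuLi, THF, 0 °C → rt; DMF, 0 °C; aq. NH4Cl
Reagents that add atoms: N,N-dimethylformamide, CN(C)C=O; n-butyllithium, [Li]CCCC (lithium of 9 only)
Why: Directed ortho-metalation occurs at the C–H between the two MOM ethers, the most acidic and doubly coordinated site, and DMF formylates the aryllithium.

Step 7
Reactants: 10 2,6-bis(methoxymethoxy)benzaldehyde
Product: 11 [2,6-bis(methoxymethoxy)phenyl]methanol
Conditions: NaBH4, MeOH, 0 °C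
Reagents that add atoms: none
Why: Borohydride reduction of an aromatic aldehyde is chemoselective and leaves the acetals untouched.

Step 8
Reactants: 11 [2,6-bis(methoxymethoxy)phenyl]methanol
Product: 12 2-(chloromethyl)-1,3-bis(methoxymethoxy)benzene
Conditions: PPh3, NCS (premixed), THF, 0 °C → rt; used promptly
Reagents that add atoms: N-chlorosuccinimide, O=C1CCC(=O)N1Cl
Why: Appel-type chlorination converts the benzylic alcohol into the chloride under neutral conditions that spare the acid-labile MOM ethers.

Step 9
Reactants: 6 tert-butyldimethyl{[(3R)-2-methylhept-1-en-6-yn-3-yl]oxy}silane; 12 2-(chloromethyl)-1,3-bis(methoxymethoxy)benzene; 13 trimethylaluminium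
Product: 15 tert-butyl({(3R,6E)-8-[2,6-bis(methoxymethoxy)phenyl]-2,6-dimethylocta-1,6-dien-3-yl}oxy)dimethylsilane, via E-alkenyldimethylalane 14 (not isolated)
Conditions: 13 (2 equiv), Cp2ZrCl2 (0.25 equiv), CH2Cl2, 0 °C → rt; volatiles removed, THF; 12, Pd(PPh3)4 (5 mol%), rt
Reagents that add atoms: trimethylaluminium (13), C[Al](C)C
Why: Cp2ZrCl2 and AlMe3 form a Zr–CH3/Al species that adds CH3 and metal syn across the terminal alkyne of 6, with CH3 on the internal carbon (future C3'') and the metal on the terminal carbon (future C2''), so that the (E)-2-methylalkenylalane 14 results; Pd(0) then inserts into the benzylic C–Cl bond of 12, the alkenyl group passes from Al to Pd, and reductive elimination forms C1''–C2'' with retention of alkene geometry. The closest known reaction type is zirconium-catalysed methylalumination of terminal alkynes with one-pot Negishi-type coupling of the alkenylalane with benzylic halides, for which electron-rich ortho-substituted benzylic chlorides are established partners. No ring is closed and no stereocentre is formed; the (R) centre of 6 is a silyl ether three carbons from the alkyne and is not touched. The step needs regioselectivity (methyl on the internal carbon), E geometry and chemoselectivity: the first is secured by the terminal alkyne, the second by syn addition followed by stereoretentive transmetalation and reductive elimination, the third by the 1,1-disubstituted isopropenyl group being inert to Cp2ZrCl2/AlMe3. Exchanging CH2Cl2 for THF before 12 is added lowers the Lewis acidity of the aluminium species so that the MOM ethers and the electron-rich benzylic chloride should not be ionised.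

Step 10
Reactants: 15 tert-butyl({(3R,6E)-8-[2,6-bis(methoxymethoxy)phenyl]-2,6-dimethylocta-1,6-dien-3-yl}oxy)dimethylsilane; 16 N-methoxy-N-methylacetamide
Product: 18 1-{3-[(2E,6R)-6-(tert-butyldimethylsilyloxy)-3,7-dimethylocta-2,7-dien-1-yl]-2,4-bis(methoxymethoxy)phenyl}ethan-1-one, via ring-lithiated arene 17 (not isolated)
Conditions: n-BuLi, TMEDA, THF, −20 → 0 °C; 16, −78 °C → rt; aq. NH4Cl
Reagents that add atoms: N-methoxy-N-methylacetamide (16), CC(=O)N(C)OC; n-butyllithium, [Li]CCCC (lithium of 17 only)
Why: Directed ortho-metalation, in which the site between the oxygens is blocked by the chain so that a MOM ether guides n-BuLi·TMEDA to the adjacent ring C–H (the two such positions are equivalent), followed by acylation of the aryllithium with a Weinreb amide, which stops at the methyl ketone.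

Step 11
Reactants: 18 1-{3-[(2E,6R)-6-(tert-butyldimethylsilyloxy)-3,7-dimethylocta-2,7-dien-1-yl]-2,4-bis(methoxymethoxy)phenyl}ethan-1-one; 19 4-(methoxymethoxy)benzaldehyde
Product: 20 (2E)-1-{3-[(2E,6R)-6-(tert-butyldimethylsilyloxy)-3,7-dimethylocta-2,7-dien-1-yl]-2,4-bis(methoxymethoxy)phenyl}-3-[4-(methoxymethoxy)phenyl]prop-2-en-1-one
Conditions: KOH, EtOH/H2O, rt
Reagents that add atoms: 4-(methoxymethoxy)benzaldehyde (19), COCOc1ccc(C=O)cc1
Why: Claisen–Schmidt condensation of a methyl ketone with a non-enolisable aromatic aldehyde should give the conjugated (E)-enone as the thermodynamic isomer, and the alkyl TBS ether and the MOM acetals are stable to ethanolic KOH.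

Step 12
Reactants: 20 (2E)-1-{3-[(2E,6R)-6-(tert-butyldimethylsilyloxy)-3,7-dimethylocta-2,7-dien-1-yl]-2,4-bis(methoxymethoxy)phenyl}-3-[4-(methoxymethoxy)phenyl]prop-2-en-1-one
Product: 21 (2E)-1-{2,4-dihydroxy-3-[(2E,6R)-6-hydroxy-3,7-dimethylocta-2,7-dien-1-yl]phenyl}-3-(4-hydroxyphenyl)prop-2-en-1-one
Conditions: 3 M aq. HCl/MeOH, rt → 40 °C
Reagents that add atoms: none
Why: Acid-catalysed acetal methanolysis removes the three aryl MOM ethers and acidic methanol also cleaves the secondary TBS ether, a standard global deprotection for MOM-protected prenylated chalcones that touches no stereocentre, with the mild temperature chosen to limit cyclisation of the phenols onto the C2''=C3'' alkene.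

**Compound list**

1 | pent-4-ynoic acid | C#CCCC(=O)O | starting material
2 | N-methoxy-N-methylpent-4-ynamide | C#CCCC(=O)N(C)OC | intermediate
3 | isopropenylmagnesium bromide | C=C(C)[Mg]Br | starting material
4 | 2-methylhept-1-en-6-yn-3-one | C=C(C)C(=O)CCC#C | intermediate
5 | (3R)-2-methylhept-1-en-6-yn-3-ol | C=C(C)[C@H](O)CCC#C | intermediate
6 | tert-butyldimethyl{[(3R)-2-methylhept-1-en-6-yn-3-yl]oxy}silane | C=C(C)[C@H](O[Si](C)(C)C(C)(C)C)CCC#C | intermediate
7 | resorcinol | Oc1cccc(O)c1 | starting material
8 | 1,3-bis(methoxymethoxy)benzene | COCOc1cccc(OCOC)c1 | intermediate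
9 | 2-lithio-1,3-bis(methoxymethoxy)benzene | [Li]c1c(OCOC)cccc1OCOC | intermediate (not isolated)
10 | 2,6-bis(methoxymethoxy)benzaldehyde | O=Cc1c(OCOC)cccc1OCOC | intermediate
11 | [2,6-bis(methoxymethoxy)phenyl]methanol | OCc1c(OCOC)cccc1OCOC | intermediate
12 | 2-(chloromethyl)-1,3-bis(methoxymethoxy)benzene | ClCc1c(OCOC)cccc1OCOC | intermediate
13 | trimethylaluminium | C[Al](C)C | starting material
14 | [(1E,5R)-5-(tert-butyldimethylsilyloxy)-2,6-dimethylhepta-1,6-dien-1-yl]dimethylalane | C=C(C)[C@H](O[Si](C)(C)C(C)(C)C)CC/C(C)=C/[Al](C)C | intermediate (not isolated)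
15 | tert-butyl({(3R,6E)-8-[2,6-bis(methoxymethoxy)phenyl]-2,6-dimethylocta-1,6-dien-3-yl}oxy)dimethylsilane | C=C(C)[C@H](O[Si](C)(C)C(C)(C)C)CC/C(C)=C/Cc1c(OCOC)cccc1OCOC | intermediate
16 | N-methoxy-N-methylacetamide | CC(=O)N(C)OC | starting material
17 | {3-[(2E,6R)-6-(tert-butyldimethylsilyloxy)-3,7-dimethylocta-2,7-dien-1-yl]-2,4-bis(methoxymethoxy)phenyl}lithium | C=C(C)[C@H](O[Si](C)(C)C(C)(C)C)CC/C(C)=C/Cc1c(OCOC)ccc([Li])c1OCOC | intermediate (not isolated)
18 | 1-{3-[(2E,6R)-6-(tert-butyldimethylsilyloxy)-3,7-dimethylocta-2,7-dien-1-yl]-2,4-bis(methoxymethoxy)phenyl}ethan-1-one | C=C(C)[C@H](O[Si](C)(C)C(C)(C)C)CC/C(C)=C/Cc1c(OCOC)ccc(C(C)=O)c1OCOC | intermediate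
19 | 4-(methoxymethoxy)benzaldehyde | COCOc1ccc(C=O)cc1 | starting material
20 | (2E)-1-{3-[(2E,6R)-6-(tert-butyldimethylsilyloxy)-3,7-dimethylocta-2,7-dien-1-yl]-2,4-bis(methoxymethoxy)phenyl}-3-[4-(methoxymethoxy)phenyl]prop-2-en-1-one | C=C(C)[C@H](O[Si](C)(C)C(C)(C)C)CC/C(C)=C/Cc1c(OCOC)ccc(C(=O)/C=C/c2ccc(OCOC)cc2)c1OCOC | intermediate
21 | (2E)-1-{2,4-dihydroxy-3-[(2E,6R)-6-hydroxy-3,7-dimethylocta-2,7-dien-1-yl]phenyl}-3-(4-hydroxyphenyl)prop-2-en-1-one | C=C(C)[C@H](O)CC/C(C)=C/Cc1c(O)ccc(C(=O)/C=C/c2ccc(O)cc2)c1O | target

**Totals**
Total step count: 12.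
Longest linear sequence: 8 steps (steps 1–4 then 9–12 from pent-4-ynoic acid; equally steps 5–8 then 9–12 from resorcinol).

**Steps most likely to fail**

Step 9. Lewis-acidic aluminium species may ionise the doubly ortho-oxygenated benzylic chloride (methyl transfer from aluminium, self-alkylation, MOM loss) faster than palladium inserts. Alternatively, transfer of the alkenyl group from aluminium to the hindered benzylpalladium may be so slow that the alane is only protonated at work-up. The fallback keeps the same two bonds but reverses the polarity of the coupling and keeps aluminium away from the benzylic halide. It leaves the route at alkenylalane 14, which is quenched with iodine (THF, −30 °C) to give, with retention of geometry, tert-butyl{[(3R,6E)-7-iodo-2,6-dimethylhepta-1,6-dien-3-yl]oxy}dimethylsilane F1. Chloride 12 is converted with zinc dust and LiCl in THF into [2,6-bis(methoxymethoxy)benzyl]zinc chloride F2. Palladium-catalysed Negishi coupling of the two (Pd(PPh3)4, THF, rt) should deliver 15, where the route resumes.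

Step 10. Deprotonation at the benzylic–allylic C1'' methylene, which is flanked by both MOM ethers, or next to the allylic silyl ether may outrun MOM-directed ring lithiation and divert the acylation to the chain. The fallback replaces deprotonation by halogen–lithium exchange. It sets out from benzylic alcohol 11, which NBS in MeCN at 0 °C should brominate para to one MOM ether and ortho to the other, giving [3-bromo-2,6-bis(methoxymethoxy)phenyl]methanol F3. The PPh3/NCS chlorination of step 8 then gives 1-bromo-3-(chloromethyl)-2,4-bis(methoxymethoxy)benzene F4. Coupling of F4 with alane 14 under the conditions of step 9 relies on Pd(0) inserting into the benzylic C–Cl bond at rt much faster than into the electron-rich aryl C–Br bond. It should give tert-butyl({(3R,6E)-8-[3-bromo-2,6-bis(methoxymethoxy)phenyl]-2,6-dimethylocta-1,6-dien-3-yl}oxy)dimethylsilane F5. Bromine–lithium exchange with n-BuLi in THF at −78 °C is faster than any deprotonation and leads to aryllithium 17, where the route is rejoined and the acylation of step 10 gives 18.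

Step 3. Enantiofacial discrimination may be insufficient because the isopropenyl group and the primary alkyl chain differ only moderately in size, and conjugate reduction may compete.

**Further compounds**

F1 | step 9 | tert-butyl{[(3R,6E)-7-iodo-2,6-dimethylhepta-1,6-dien-3-yl]oxy}dimethylsilane | C=C(C)[C@H](O[Si](C)(C)C(C)(C)C)CC/C(C)=C/I
F2 | step 9 | [2,6-bis(methoxymethoxy)benzyl]zinc chloride | Cl[Zn]Cc1c(OCOC)cccc1OCOC
F3 | step 10 | [3-bromo-2,6-bis(methoxymethoxy)phenyl]methanol | OCc1c(OCOC)ccc(Br)c1OCOC
F4 | step 10 | 1-bromo-3-(chloromethyl)-2,4-bis(methoxymethoxy)benzene | ClCc1c(OCOC)ccc(Br)c1OCOC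
F5 | step 10 | tert-butyl({(3R,6E)-8-[3-bromo-2,6-bis(methoxymethoxy)phenyl]-2,6-dimethylocta-1,6-dien-3-yl}oxy)dimethylsilane | C=C(C)[C@H](O[Si](C)(C)C(C)(C)C)CC/C(C)=C/Cc1c(OCOC)ccc(Br)c1OCOC
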